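The route rests on breaking the aryl ether bond O1–C8a of ring C. C8a sits ortho to the C4 ketone and meta to both ring A oxygens (on C5 and C7), so a fluorine placed there is activated for intramolecular SNAr by the C2 alkoxide. In one operation the key step closes ring C of an open-chain anti-(2R,3R)-2,3-dihydroxy ketone whose ring A already carries the fluorine next to the prenyl group; both stereocentres are set earlier (poly-L-leucine epoxidation of an E-chalcone, invertive hydrolysis) and are not touched by the closure. Ring A comes from a symmetrical difluoronitrile by one SNAr, directed metalation and prenylation.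

Key step: step 7

Remark: flavonoid numbering (O1, C2, C3, C4, C4a, C5 to C8, C8a; rings A, B, C) is used for the target and the chromanones; prenyl = 3-methylbut-2-en-1-yl, allyl = prop-2-en-1-yl; poly-L-leucine is assumed to show its usual sense of induction for E-chalcones, giving the (2R,3S)-epoxide.

Step 1
Reactants: 1 2,6-difluoro-4-methoxybenzonitrile
Product: 2 2-fluoro-4-methoxy-6-(allyloxy)benzonitrile
Conditions: allyl alcohol (1.05 equiv), NaH (1.05 equiv), THF, 0 °C to rt
Reagents that add atoms: allyl alcohol, C=CCO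
Why: Nucleophilic aromatic substitution (SNAr) ortho to the nitrile; the two fluorines of 1 are equivalent, so there is no regiochemical question, and the alkoxy group that has entered slows a second substitution.

Step 2
Reactants: 2 2-fluoro-4-methoxy-6-(allyloxy)benzonitrile
Product: 4 2-fluoro-4-methoxy-3-prenyl-6-(allyloxy)benzonitrile, via aryllithium 3 (not isolated)
Conditions: LiN(i-Pr)2 (1.05 equiv), THF, −78 °C; CuBr·SMe2 (10 mol %), prenyl bromide (1.2 equiv), −78 to −20 °C; aq. NH4Cl
Reagents that add atoms: prenyl bromide (1-bromo-3-methylbut-2-ene), CC(C)=CCBr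
Why: Directed ortho-metalation then copper-catalysed allylic substitution: the amide base should remove the most acidic ring hydrogen, the one flanked by fluorine and methoxy rather than the one between two alkoxy groups, at a temperature too low for LiF loss to an aryne, and the aryllithium (diarylcuprate regime) should attack prenyl bromide at its unhindered CH2 terminus to give the linear prenyl arene.

Step 3
Reactants: 4 2-fluoro-4-methoxy-3-prenyl-6-(allyloxy)benzonitrile
Product: 7 1-[2-fluoro-4-methoxy-3-prenyl-6-(allyloxy)phenyl]ethan-1-one, via bromomagnesium ketimide 5 (not isolated), via N-H ketimine 6 (not isolated)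
Conditions: MeMgBr (2.5 equiv), THF/toluene, 60 °C; then 1 M aq. HCl, THF, rt
Reagents that add atoms: methylmagnesium bromide, C[Mg]Br; water, O
Why: Grignard addition to a nitrile stops at the N-magnesio ketimide, which cannot add a second equivalent, and mild acidic hydrolysis of the ketimine releases the methyl ketone.

Step 4
Reactants: 7 1-[2-fluoro-4-methoxy-3-prenyl-6-(allyloxy)phenyl]ethan-1-one; 8 4-(allyloxy)benzaldehyde
Product: 10 (E)-1-[2-fluoro-4-methoxy-3-prenyl-6-(allyloxy)phenyl]-3-[4-(allyloxy)phenyl]prop-2-en-1-one, via aldol adduct 9 (not isolated)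
Conditions: KOH (aq.), EtOH, 0 °C to rt
Reagents that add atoms: none
Why: Claisen–Schmidt condensation (crossed aldol of the methyl ketone with a non-enolisable aldehyde, then E1cB dehydration) should give the thermodynamically favoured E-enone.

Step 5
Reactants: 10 (E)-1-[2-fluoro-4-methoxy-3-prenyl-6-(allyloxy)phenyl]-3-[4-(allyloxy)phenyl]prop-2-en-1-one
Product: 11 [2-fluoro-4-methoxy-3-prenyl-6-(allyloxy)phenyl]{(2R,3S)-3-[4-(allyloxy)phenyl]oxiran-2-yl}methanone (trans)
Conditions: poly-L-leucine, urea·H2O2, DBU, THF, rt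
Reagents that add atoms: urea–hydrogen peroxide, NC(N)=O.OO
Why: Julia–Colonna epoxidation (Weitz–Scheffer conjugate addition of hydroperoxide inside the helical L-polypeptide) should set both stereocentres as the trans-(2R,3S)-epoxide and, being nucleophilic, leaves the electron-rich prenyl and allyl alkenes untouched.

Step 6
Reactants: 11 [2-fluoro-4-methoxy-3-prenyl-6-(allyloxy)phenyl]{(2R,3S)-3-[4-(allyloxy)phenyl]oxiran-2-yl}methanone
Product: 12 (2R,3R)-1-[2-fluoro-4-methoxy-3-prenyl-6-(allyloxy)phenyl]-3-[4-(allyloxy)phenyl]-2,3-dihydroxypropan-1-one (anti diol)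
Conditions: HClO4 (aq., cat.), THF/H2O, 0 °C
Reagents that add atoms: water, O
Why: Acid-catalysed epoxide hydrolysis: water should attack the benzylic carbon (the carbon next to the carbonyl cannot carry positive charge) from the side opposite the leaving oxygen, so this centre is inverted from S to R while the carbon next to the carbonyl keeps its C–O bond, giving the anti-(2R,3R)-diol.

Step 7
Reactants: 12 (2R,3R)-1-[2-fluoro-4-methoxy-3-prenyl-6-(allyloxy)phenyl]-3-[4-(allyloxy)phenyl]-2,3-dihydroxypropan-1-one
Product: 15 (2R,3R)-3-hydroxy-7-methoxy-8-prenyl-5-(allyloxy)-2-[4-(allyloxy)phenyl]chroman-4-one (2,3-trans), via dipotassium dialkoxide 13 (not isolated), via potassium chromanone 3-alkoxide 14 (not isolated)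
Conditions: KN(SiMe3)2 (2.2 equiv), THF, −78 to 0 °C, argon; then 1 M aq. HCl
Reagents that add atoms: none
Why: Double deprotonation gives dialkoxide 13, whose benzylic alkoxide (future O1) adds to the fluorine-bearing ring carbon (future C8a) ortho to the ketone to form a Meisenheimer-type enolate that expels fluoride (addition–elimination, SNAr). The closest known reaction type is the intramolecular SNAr of tethered alkoxides onto 2-fluoroaryl ketones to give chroman-4-ones. Ring C closes in a 6-endo-trig mode (attack on the ring carbon of the aryl C=C conjugated with the ketone), whereas attack by the other alkoxide would be a 5-endo-trig closure that cannot reach that carbon at the required angle. No stereocentre is made or broken: C2 and C3 are carried over unchanged and end as the trans-diequatorial (2R,3R) pair, which is also the thermodynamically preferred arrangement. The step needs ring closure to outrun retro-aldol cleavage and epimerisation at C3, and keeping the hydroxyl next to the ketone deprotonated should secure this, because cleavage would have to expel an enediolate dianion and the adjacent C–H is no longer acidic. Site selectivity is fixed by the substrate, since only one fluorine is left on ring A and the oxygens on C5 and C7 are meta to it.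

Step 8
Reactants: 15 (2R,3R)-3-hydroxy-7-methoxy-8-prenyl-5-(allyloxy)-2-[4-(allyloxy)phenyl]chroman-4-one
Product: 16 (2R,3R)-3,5-dihydroxy-2-(4-hydroxyphenyl)-7-methoxy-8-prenylchroman-4-one (CNP0265127.1)
Conditions: Pd(PPh3)4 (5 mol %), morpholine (6 equiv), THF, rt, degassed
Reagents that add atoms: none
Why: Tsuji–Trost-type deallylation: zerovalent palladium should ionise both aryl allyl ethers to π-allyl complexes that morpholine intercepts, while the prenyl group (no leaving group) and both stereocentres are unaffected under these near-neutral conditions.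

Compound list
1 | 2,6-difluoro-4-methoxybenzonitrile | N#Cc1c(F)cc(OC)cc1F | starting material
2 | 2-fluoro-4-methoxy-6-(allyloxy)benzonitrile | N#Cc1c(F)cc(OC)cc1OCC=C | intermediate
3 | [4-(allyloxy)-3-cyano-2-fluoro-6-methoxyphenyl]lithium | [Li]c1c(OC)cc(OCC=C)c(C#N)c1F | intermediate
4 | 2-fluoro-4-methoxy-3-prenyl-6-(allyloxy)benzonitrile | N#Cc1c(OCC=C)cc(OC)c(CC=C(C)C)c1F | intermediate
5 | bromomagnesium ketimide of 7 (N–MgBr) | CC(=N[Mg]Br)c1c(OCC=C)cc(OC)c(CC=C(C)C)c1F | intermediate
6 | 1-[2-fluoro-4-methoxy-3-prenyl-6-(allyloxy)phenyl]ethan-1-imine | CC(=N)c1c(OCC=C)cc(OC)c(CC=C(C)C)c1F | intermediate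
7 | 1-[2-fluoro-4-methoxy-3-prenyl-6-(allyloxy)phenyl]ethan-1-one | CC(=O)c1c(OCC=C)cc(OC)c(CC=C(C)C)c1F | intermediate
8 | 4-(allyloxy)benzaldehyde | O=Cc1ccc(OCC=C)cc1 | starting material
9 | racemic 1-[2-fluoro-4-methoxy-3-prenyl-6-(allyloxy)phenyl]-3-[4-(allyloxy)phenyl]-3-hydroxypropan-1-one | O=C(CC(O)c1ccc(OCC=C)cc1)c1c(OCC=C)cc(OC)c(CC=C(C)C)c1F | intermediate
10 | (E)-1-[2-fluoro-4-methoxy-3-prenyl-6-(allyloxy)phenyl]-3-[4-(allyloxy)phenyl]prop-2-en-1-one | O=C(/C=C/c1ccc(OCC=C)cc1)c1c(OCC=C)cc(OC)c(CC=C(C)C)c1F | intermediate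
11 | [2-fluoro-4-methoxy-3-prenyl-6-(allyloxy)phenyl]{(2R,3S)-3-[4-(allyloxy)phenyl]oxiran-2-yl}methanone | O=C(c1c(OCC=C)cc(OC)c(CC=C(C)C)c1F)[C@@H]1O[C@H]1c1ccc(OCC=C)cc1 | intermediate
12 | (2R,3R)-1-[2-fluoro-4-methoxy-3-prenyl-6-(allyloxy)phenyl]-3-[4-(allyloxy)phenyl]-2,3-dihydroxypropan-1-one | O[C@H](c1ccc(OCC=C)cc1)[C@@H](O)C(=O)c1c(OCC=C)cc(OC)c(CC=C(C)C)c1F | intermediate
13 | dipotassium 2,3-dialkoxide of 12 | [K+].[K+].[O-][C@H](c1ccc(OCC=C)cc1)[C@@H]([O-])C(=O)c1c(OCC=C)cc(OC)c(CC=C(C)C)c1F | intermediate
14 | potassium 3-alkoxide of 15 | [K+].COc1cc(OCC=C)c2c(c1CC=C(C)C)O[C@H](c1ccc(OCC=C)cc1)[C@@H]([O-])C2=O | intermediate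
15 | (2R,3R)-3-hydroxy-7-methoxy-8-prenyl-5-(allyloxy)-2-[4-(allyloxy)phenyl]chroman-4-one | COc1cc(OCC=C)c2c(c1CC=C(C)C)O[C@H](c1ccc(OCC=C)cc1)[C@@H](O)C2=O | intermediate
16 | (2R,3R)-3,5-dihydroxy-2-(4-hydroxyphenyl)-7-methoxy-8-prenylchroman-4-one | COc1cc(O)c2c(c1CC=C(C)C)O[C@H](c1ccc(O)cc1)[C@@H](O)C2=O | target

Total step count: 8. Longest linear sequence: 8 steps (1 to 16; aldehyde 8 enters at step 4).

Steps most likely to fail

Step 7. Retro-aldol fragmentation of the benzylic alkoxide, or enolisation at the carbon next to the ketone, may overtake a ring closure that is slowed by the prenyl group beside the fluorine. The fallback sets out from 12 and comes back at 15. Both hydroxyls of 12 are silylated (Et3SiOTf, 2,6-lutidine, CH2Cl2) to the bis(triethylsilyl) ether F1. A substoichiometric amount of anhydrous Bu4NF in THF then unmasks the alkoxide only transiently by Si–F exchange, and the fluoride expelled from the ring carries the chain. A silyl group lost first from the oxygen next to the ketone is passed back by 1,4-O-to-O migration, so no free dialkoxide builds up. This should give the 3-O-triethylsilyl chromanone F2, and HF·pyridine removes the remaining silyl group to return the route to 15.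

Step 6. The p-alkoxybenzylic C–O bond may ionise before water arrives, so that capture occurs from both faces and configuration at that carbon leaks, and the epoxy ketone may undergo an acid-induced acyl shift. The fallback sets out from 10 and comes back at 12, and it keeps the benzylic C–O bond instead of inverting it. Epoxidation of 10 with poly-D-leucine (urea·H2O2, DBU) should give the enantiomeric (2S,3R)-epoxy ketone F3. SmI2 (THF/MeOH, −78 °C) cleaves only the C–O bond next to the carbonyl, giving the (S)-β-hydroxy ketone F4 with the benzylic centre intact. The dianion of F4 (LiN(i-Pr)2, 2.2 equiv, −78 °C) is hydroxylated with 2-(phenylsulfonyl)-3-phenyloxaziridine, an oxidant that spares the prenyl and allyl alkenes. Attack should occur anti to the benzylic substituent within the lithium chelate, and a cold quench returns the route to 12.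

Step 5. The di-ortho-substituted aryl ketone is twisted out of the enone plane and may bind poorly to the peptide helix, giving slow conversion and weak enantio-induction. The fallback sets out from 10 and comes back at 11. Luche reduction (NaBH4, CeCl3·7H2O, MeOH) gives the racemic allylic alcohol F5. A Sharpless kinetic resolution (Ti(O-i-Pr)4, L-(+)-diisopropyl tartrate, t-BuOOH, 4 Å sieves, CH2Cl2, −20 °C, stopped near half conversion) is chemoselective for the allylic alcohol over the prenyl and allyl groups. It should epoxidise the fast-reacting enantiomer to the erythro epoxy alcohol F6, which is separated from the unreacted enantiomer. Dess–Martin oxidation of the carbinol returns the route to 11.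

Further compounds
F1 | step 7 | (2R,3R)-1-[2-fluoro-4-methoxy-3-prenyl-6-(allyloxy)phenyl]-3-[4-(allyloxy)phenyl]-2,3-bis(triethylsilyloxy)propan-1-one | CC[Si](CC)(CC)O[C@H](c1ccc(OCC=C)cc1)[C@@H](O[Si](CC)(CC)CC)C(=O)c1c(OCC=C)cc(OC)c(CC=C(C)C)c1F
F2 | step 7 | (2R,3R)-7-methoxy-8-prenyl-5-(allyloxy)-2-[4-(allyloxy)phenyl]-3-(triethylsilyloxy)chroman-4-one | COc1cc(OCC=C)c2c(c1CC=C(C)C)O[C@H](c1ccc(OCC=C)cc1)[C@@H](O[Si](CC)(CC)CC)C2=O
F3 | step 6 | [2-fluoro-4-methoxy-3-prenyl-6-(allyloxy)phenyl]{(2S,3R)-3-[4-(allyloxy)phenyl]oxiran-2-yl}methanone | O=C(c1c(OCC=C)cc(OC)c(CC=C(C)C)c1F)[C@H]1O[C@@H]1c1ccc(OCC=C)cc1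
F4 | step 6 | (3S)-1-[2-fluoro-4-methoxy-3-prenyl-6-(allyloxy)phenyl]-3-[4-(allyloxy)phenyl]-3-hydroxypropan-1-one | O[C@H](c1ccc(OCC=C)cc1)CC(=O)c1c(OCC=C)cc(OC)c(CC=C(C)C)c1F
F5 | step 5 | racemic (E)-1-[2-fluoro-4-methoxy-3-prenyl-6-(allyloxy)phenyl]-3-[4-(allyloxy)phenyl]prop-2-en-1-ol | OC(/C=C/c1ccc(OCC=C)cc1)c1c(OCC=C)cc(OC)c(CC=C(C)C)c1F
F6 | step 5 | (S)-[2-fluoro-4-methoxy-3-prenyl-6-(allyloxy)phenyl]{(2S,3S)-3-[4-(allyloxy)phenyl]oxiran-2-yl}methanol | O[C@@H](c1c(OCC=C)cc(OC)c(CC=C(C)C)c1F)[C@@H]1O[C@H]1c1ccc(OCC=C)cc1
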